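(The earlier runs and the new flask are simulated from invented constants.)

The constants I want are two, one per hand, and the excess hangs on their ratio s, the selectivity factor. The runs so far and the questions are these:

- dusk: left-handed substrate 0.20 M; right-handed substrate 0.20 M; reagent 1.6 M; free catalyst 20 mM; racemization catalyst 5 mM; run made earlier
- flask: left-handed substrate 0.20 M; reagent 0.800 M; free catalyst 20 mM; racemization catalyst 5.0 mM; right-handed substrate 0.20 M; time 8.0 min

dusk run (percent of the left-handed substrate and right-handed substrate together charged)

| time / s | left-handed product / % | right-handed product / % |
|---|---|---|
| 10.0 | 3.3 | 0 |
| 12.0 | 5.4 | 0.7 |
| 20.0 | 7.2 | 1.2 |
| 30.0 | 9.4 | 1.2 |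
| 50.0 | 16.3 | 3.2 |

(scatter of a reading: 0.5 percentage points)

- free catalyst is single-handed; left-handed substrate and right-handed substrate are mirror images of each other, charged as a racemate, each of them at the stated concentration
- the numbers in the tables scatter with a standard deviation of 0.5 percentage points
- an excess is below zero if the other one leads

- left-handed product and right-handed product together, in percent of the left-handed substrate and right-handed substrate charged together, at 8.0 min
- excess of left-handed product over right-handed product in the product at 8.0 min
- whether the exchange between left-handed substrate and right-handed substrate keeps pace with the reaction: how far the product's excess at 8.0 min gets from its value without exchange to its value with instant exchange (above 80% keeps pace, below 20% hardly takes part, else lags behind)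

I read the two product columns of the dusk run against each other. Row by row the ratio jumps, 7.83 at 30.0 s and 5.09 at 50.0 s, but a right-handed reading of 1.2% carries a scatter of 0.5 percentage points, so single rows say little. I therefore sum the columns, which gives s = 6.60. That is a reading: the right-handed sum is 6.3 points with a scatter of 1.1 points.

I assume that reagent and free catalyst act on both hands to the same order, so they cancel in the ratio. Left-handed product then forms s times x as fast as right-handed product, where x is left-handed over right-handed substrate. The running excess is (sx − 1)/(sx + 1). If exchange holds x at one, the product's excess stands at the ceiling excess E = 73.7%. Any lag in the exchange lets x sink below one and pulls the excess under E. The dusk ratios show no drift beyond their scatter, so the lag can't be read from them. I commit to an excess under E at 8.0 min, without a figure for the gap.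

The forecast gives 49% of the two products together, an excess of 63%, lower than E, and for the exchange lags behind, “a best guess”.

The flask gives 55.9% of the two products together and an excess of 70.8%; the exchange lags behind, at 70% of the way.

    reagent + free catalyst + left-handed substrate → free catalyst + left-handed product (k = 0.244 /M²/s)
    reagent + free catalyst + right-handed substrate → free catalyst + right-handed product (k = 0.0342 /M²/s)
    left-handed substrate + racemization catalyst ⇌ right-handed substrate + racemization catalyst, rate k3*[racemization catalyst]*[left-handed substrate] forward; the back reaction follows from the equilibrium constant (k = 4.81 /M/s)
    2 racemization catalyst ⇌ resting dimer, settled at all times (K = 1100 /M)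
    2 racemization catalyst → spent catalyst (k = 1.96 /M/s)

At 8.00 min the flask holds left-handed substrate at 19.1% against right-handed at 25.0%, so x is 0.767. With my s the running excess there is 67.0%, and the flask's accumulated 70.8% lies between that and E, below E. In the neighbour flask with 0.20 M of reagent, the substrates stand at 39.4% and 41.9% at the same time, so x is 0.941, closer to one than in the flask, and E, which carries the scatter of s, lies 0.60 points under that neighbour's excess of 74.3%.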